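**Strategy.** Ring A (C1–C5, C10; labdane numbering), the bromocyclohexane, is closed last by a Robinson-type aldol condensation: methyl-ketone carbon C4 of a 3-oxobutyl chain on quaternary C10 adds to the ring-B ketone C5 of a precursor that already holds ring B, the C8–O–C15 oxocane and its epoxide. The step exploits the 1,5-diketone relationship C3/C5 across C10. The resulting Δ4-3-ketone is the handle for the C4 gem-dimethyl group and a 3-bromo-2,5-diene, whose HAT hydrogenation sets C3 and C5 in one event. C9 and C10 are relayed from C8, set by CuH desymmetrisation of a p-cresol-derived dienone.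

Key step: step 8

Assumption: labdane numbering is used (ring A = C1–C5/C10, ring B = C5–C10, C11–C15 chain bridged as C8–O–C15, C13–C14 epoxide; β = face of the C10 methyl). The sense of induction given for the two chiral catalysts (steps 2 and 7) follows the usual models; the antipodal catalyst is used if it proves opposite.

**Step 1**
Reactants: 1 p-cresol; 2 allyl alcohol
Product: 3 4-(allyloxy)-4-methylcyclohexa-2,5-dien-1-one
Conditions: PhI(OAc)2, allyl alcohol (solvent), 0 °C to rt
Reagents that add atoms: none
Why: Oxidative dearomatisation of a para-alkylphenol by a λ3-iodane, in which the solvent alcohol captures the phenoxenium-type intermediate at the para carbon to give the achiral quinol ether.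

**Step 2**
Reactants: 3 4-(allyloxy)-4-methylcyclohexa-2,5-dien-1-one
Product: 4 (R)-4-(allyloxy)-4-methylcyclohex-2-en-1-one
Conditions: Cu(OAc)2 (5 mol%), (S,S)-Ph-BPE (6 mol%), (MeO)2MeSiH, t-BuOH, toluene, −40 °C
Reagents that add atoms: none
Why: CuH-catalysed enantioselective conjugate reduction desymmetrises the 4,4-disubstituted cyclohexadienone, the chiral Cu–H reducing one of the two enantiotopic enone arms so that C8 becomes stereogenic with the (R) configuration.

**Step 3**
Reactants: 4 (R)-4-(allyloxy)-4-methylcyclohex-2-en-1-one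
Product: 5 (R)-4-(allyloxy)-2-iodo-4-methylcyclohex-2-en-1-one
Conditions: I2, pyridine, CH2Cl2, 0 °C to rt
Reagents that add atoms: iodine, II
Why: Johnson α-iodination of an enone (pyridine conjugate addition, iodination, elimination), which leaves the quaternary C8 untouched.

**Step 4**
Reactants: 5 (R)-4-(allyloxy)-2-iodo-4-methylcyclohex-2-en-1-one
Product: 6 (R)-4-(allyloxy)-2,4-dimethylcyclohex-2-en-1-one
Conditions: MeZnCl, Pd(PPh3)4 (5 mol%), THF, 40 °C
Reagents that add atoms: methylzinc chloride, C[Zn]Cl
Why: Negishi coupling of the α-iodoenone installs the future C10 methyl, so that the enolate of the next step is formed at C10 only.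

**Step 5**
Reactants: 6 (R)-4-(allyloxy)-2,4-dimethylcyclohex-2-en-1-one; 7 4-bromo-2-methylbut-1-ene; 8 3-(trimethylsilyl)but-3-en-2-one
Product: 11 (2R,3R,4R)-4-(allyloxy)-2,4-dimethyl-3-(3-methylbut-3-en-1-yl)-2-(3-oxobutyl)cyclohexan-1-one, via Grignard reagent 9 (not isolated), via alpha-silyl diketone 10 (not isolated)
Conditions: 7, Mg, THF; CuBr·SMe2 (20 mol%), 6, THF, −40 to −10 °C; then 8, −78 to −30 °C; then TBAF/AcOH, THF, 0 °C
Reagents that add atoms: none
Why: Copper-catalysed conjugate addition followed by Michael trapping of the regiodefined enolate with an α-silyl vinyl ketone (Stork–Ganem/Boeckman sequence) should place the chain on C9 anti to the pseudoaxial C8–O bond (γ-alkoxy enone rule) and the acceptor on C10 trans to the new C9 chain, after which buffered fluoride removes the α-silyl group.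

**Step 6**
Reactants: 11 (2R,3R,4R)-4-(allyloxy)-2,4-dimethyl-3-(3-methylbut-3-en-1-yl)-2-(3-oxobutyl)cyclohexan-1-one
Product: 12 trans-fused oxocene diketone (8α,15-ether; 13Z-ene; 10β-methyl; 10α-(3-oxobutyl); 5-one)
Conditions: Grubbs II (5 mol%), CH2Cl2 (3 mM), 40 °C
Reagents that add atoms: none
Why: Ring-closing metathesis between the allyl ether and the 1,1-disubstituted alkene closes the oxocene, the trans-diequatorial C8–O and C9–C11 bonds pre-organising the two chains and the eight-membered ring enforcing the Z alkene.

**Step 7**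
Reactants: 12 trans-fused oxocene diketone
Product: 13 epoxy diketone ((13R,14S)-13,14-epoxide of 12)
Conditions: ent-Shi ketone (L-fructose-derived, 30 mol%), Oxone, K2CO3, Bu4NHSO4, MeCN/DMM/aq. buffer (pH 10.5), 0 °C
Reagents that add atoms: Oxone (potassium peroxymonosulfate), [K+].[O-]S(=O)(=O)OO
Why: Shi asymmetric epoxidation (dioxirane, spiro transition state) of the only alkene, with the ketone antipode that is expected, by analogy with 1-substituted cycloalkenes, to deliver oxygen to the face giving the (13R,14S) epoxide.

**Step 8**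
Reactants: 13 epoxy diketone
Product: 15 tricyclic Δ4-3-ketone (ring A closed), via ketol 14 (not isolated)
Conditions: NaOMe (0.3 equiv), MeOH, 0 to 50 °C
Reagents that add atoms: none
Why: Methoxide reversibly enolises the methyl ketone toward C4, this enolate adds to the C5 ketone to give ketol 14, and E1cB loss of water gives the conjugated Δ4-3-ketone. This is the cyclisation half of the Robinson annulation, an intramolecular aldol condensation of a 1,5-diketone. Ring A is closed through the C4–C5 bond in a 6-(enolexo)-exo-trig mode, and no other ring is formed. No new stereocentre survives the step (C5 becomes sp2 and is set in step 12), and C10, being quaternary, cannot epimerise. The selectivity needed is fused over bridged aldolisation (C6 enolate onto the C3 ketone) and survival of the epoxide; the bridged ketol forms reversibly and only the fused ketol can dehydrate into conjugation, while a trisubstituted epoxide should be inert to catalytic methoxide at this temperature.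

**Step 9**
Reactants: 15 tricyclic Δ4-3-ketone
Product: 16 4,4-dimethyl-Δ5-3-ketone
Conditions: t-BuOK (3 equiv), MeI (excess), t-BuOH/THF, 0 °C to rt
Reagents that add atoms: iodomethane, CI
Why: Deconjugative α,α-dimethylation of a Δ4-3-ketone through its dienolate, the classical route to 4,4-dimethyl-Δ5-3-ketones, which builds the quaternary C4 and moves the alkene to C5=C6.

**Step 10**
Reactants: 16 4,4-dimethyl-Δ5-3-ketone
Product: 17 Δ2,Δ5-dienyl 3-triflate
Conditions: KHMDS, THF, −78 °C; PhNTf2, −78 to 0 °C
Reagents that add atoms: N-phenyl-bis(trifluoromethanesulfonimide), O=S(=O)(N(c1ccccc1)S(=O)(=O)C(F)(F)F)C(F)(F)F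
Why: Enol triflate formation, regiospecific because the ketone can enolise only toward C2 (C4 is quaternary).

**Step 11**
Reactants: 17 Δ2,Δ5-dienyl 3-triflate
Product: 18 3-bromo-2,5-diene
Conditions: Ni(cod)2 (10 mol%), LiBr, DMA/THF, rt
Reagents that add atoms: lithium bromide, [Li+].[Br-]
Why: Nickel-catalysed exchange of an enol triflate for bromide (oxidative addition, triflate/bromide exchange, reductive elimination) places bromine on C3 without touching the epoxide.

**Step 12**
Reactants: 18 3-bromo-2,5-diene
Product: 19 target CNP0311742.2 ((3S,5R,8R,9R,10S,13R,14S)-3β-bromo-8α,15:13,14-diepoxylabdane)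
Conditions: Mn(dpm)3 (10 mol%), PhSiH3, t-BuOOH, i-PrOH, rt
Reagents that add atoms: none
Why: Mn-hydride HAT hydrogenation, a method reported to reduce haloalkenes without C–X cleavage and to give thermodynamic stereocontrol, should form the tertiary C5 and the α-bromo C3 radicals and quench both from the α-face (the β-face is screened by the axial C10 and C4β methyls), giving the trans A/B fusion and the equatorial 3β-bromide.

**Compound list**
1 | p-cresol (4-methylphenol) | Cc1ccc(O)cc1 | starting material
2 | allyl alcohol | C=CCO | starting material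
3 | 4-(allyloxy)-4-methylcyclohexa-2,5-dien-1-one | CC1(OCC=C)C=CC(=O)C=C1 | intermediate
4 | (R)-4-(allyloxy)-4-methylcyclohex-2-en-1-one | C[C@]1(OCC=C)C=CC(=O)CC1 | intermediate
5 | (R)-4-(allyloxy)-2-iodo-4-methylcyclohex-2-en-1-one | C[C@]1(OCC=C)C=C(I)C(=O)CC1 | intermediate
6 | (R)-4-(allyloxy)-2,4-dimethylcyclohex-2-en-1-one | C[C@]1(OCC=C)C=C(C)C(=O)CC1 | intermediate
7 | 4-bromo-2-methylbut-1-ene | C=C(C)CCBr | starting material
8 | 3-(trimethylsilyl)but-3-en-2-one | CC(=O)C(=C)[Si](C)(C)C | starting material
9 | (3-methylbut-3-en-1-yl)magnesium bromide | C=C(C)CC[Mg]Br | intermediate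
10 | alpha-silyl diketone (Michael adduct, mixture at the silyl-bearing carbon) | CC(=O)C(C[C@]1(C)[C@@H](CCC(C)=C)[C@](C)(OCC=C)CCC1=O)[Si](C)(C)C | intermediate
11 | (2R,3R,4R)-4-(allyloxy)-2,4-dimethyl-3-(3-methylbut-3-en-1-yl)-2-(3-oxobutyl)cyclohexan-1-one | CC(=O)CC[C@]1(C)[C@@H](CCC(C)=C)[C@](C)(OCC=C)CCC1=O | intermediate
12 | trans-fused oxocene diketone (8α,15-ether; 13Z-ene; 10β-methyl; 10α-(3-oxobutyl); 5-one) | CC(=O)CC[C@]1(C)[C@H]2CC/C(C)=C\CO[C@]2(C)CCC1=O | intermediate
13 | epoxy diketone ((13R,14S)-13,14-epoxide of 12) | CC(=O)CC[C@]1(C)[C@H]2CC[C@@]3(C)O[C@H]3CO[C@]2(C)CCC1=O | intermediate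
14 | ketol (5β-hydroxy-3-ketone, cis-fused A/B; C5 configuration immaterial) | O=C1CC[C@]2(C)[C@H]3CC[C@@]4(C)O[C@H]4CO[C@]3(C)CC[C@]2(O)C1 | intermediate
15 | tricyclic Δ4-3-ketone | O=C1CC[C@]2(C)[C@H]3CC[C@@]4(C)O[C@H]4CO[C@]3(C)CCC2=C1 | intermediate
16 | 4,4-dimethyl-Δ5-3-ketone | CC1(C)C(=O)CC[C@]2(C)[C@H]3CC[C@@]4(C)O[C@H]4CO[C@]3(C)CC=C12 | intermediate
17 | Δ2,Δ5-dienyl 3-triflate | CC1(C)C(OS(=O)(=O)C(F)(F)F)=CC[C@]2(C)[C@H]3CC[C@@]4(C)O[C@H]4CO[C@]3(C)CC=C12 | intermediate
18 | 3-bromo-2,5-diene | CC1(C)C(Br)=CC[C@]2(C)[C@H]3CC[C@@]4(C)O[C@H]4CO[C@]3(C)CC=C12 | intermediate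
19 | CNP0311742.2 | CC1(C)[C@@H](Br)CC[C@]2(C)[C@H]3CC[C@@]4(C)O[C@H]4CO[C@]3(C)CC[C@@H]12 | target

**Totals**
Total step count: 12. Longest linear sequence: 12 steps (from p-cresol).

**Steps most likely to fail**

Step 12. The α-bromo radical at C3 may lose bromine or be reduced further (hydrodebromination), H-atom transfer to the hindered Δ5 alkene may be slow, and the second H-transfer at C3 may not be fully face-selective. The fallback sets out from 16. Hydrogenation over Pd/C (EtOAc) from the open α-face should give the 5α-ketone F1. L-Selectride (THF, −78 °C) should then give the axial 3α-alcohol F2, and Tf2O/pyridine the 3α-triflate F3. SN2 displacement with Bu4NBr in toluene inverts C3 and returns to 19.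

Step 5. Conjugate addition to the hindered α-methyl enone may be slow, with competing 1,2-addition, and the magnesium enolate may be captured incompletely by 8 (proton transfer or polymerisation of the acceptor). The fallback sets out from 6 and 9. A TMSCl-accelerated copper-catalysed addition (CuBr·SMe2, TMSCl, DMPU, THF, −78 °C) should give the regiodefined trimethylsilyl enol ether F4. MeLi (THF, 0 °C) regenerates the lithium enolate, which is trapped with 8 at −78 °C to come back at 10, and from there to 11 as in the route.

Step 7. The facial bias of the oxocene may oppose the catalyst, so that oxygen is delivered with poor facial selectivity. The fallback sets out from 12. NBS in THF/H2O (0 °C) should put Br+ on the exposed face and open the bromonium ion with water anti at C13, giving the bromohydrin F5. K2CO3 in MeOH (0 °C) then closes the epoxide on the hidden face with inversion at C14, coming back at 13.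

**Further compounds**
F1 | step 12 | 4,4-dimethyl-5α-3-ketone (Δ5 hydrogenated) | CC1(C)C(=O)CC[C@]2(C)[C@H]3CC[C@@]4(C)O[C@H]4CO[C@]3(C)CC[C@@H]12
F2 | step 12 | 3α-alcohol | CC1(C)[C@H](O)CC[C@]2(C)[C@H]3CC[C@@]4(C)O[C@H]4CO[C@]3(C)CC[C@@H]12
F3 | step 12 | 3α-triflate | CC1(C)[C@H](OS(=O)(=O)C(F)(F)F)CC[C@]2(C)[C@H]3CC[C@@]4(C)O[C@H]4CO[C@]3(C)CC[C@@H]12
F4 | step 5 | trimethylsilyl enol ether of the conjugate adduct | C=C(C)CC[C@@H]1C(C)=C(O[Si](C)(C)C)CC[C@@]1(C)OCC=C
F5 | step 7 | bromohydrin (13-hydroxy-14-bromo) | CC(=O)CC[C@]1(C)[C@H]2CC[C@@](C)(O)[C@H](Br)CO[C@]2(C)CCC1=O
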